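**Assumptions (one line):** The SMILES is read as 1,2‑trans, (1S,2R). 4‑Vinylguaiacol, (S)‑3‑butene‑1,2‑diol and 4‑(benzyloxy)‑3‑hydroxybenzaldehyde are taken as commercial.

## Retrosynthetic overview
1. Vitedoin A ⇐ debenzylation ⇐ chemoselective reduction of the C9 aldehyde ⇐ C2 epimerisation to trans ⇐ oxidative cleavage of a C2 vinyl group.
2. The dihydronaphthalene ring is closed last, by intramolecular aldol condensation (C3–C4) between the aryl aldehyde and a CH2CHO side chain.
3. The C2–C3 bond (vinyl plus CH2CHO on C2) comes from a second Claisen ([3,3]) rearrangement of an E‑allylic alcohol.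
4. The key C8a–C1 bond and the C1 stereocentre come from an aromatic Claisen rearrangement. Chirality is transferred from the carbinol carbon of (S)‑3‑butene‑1,2‑diol (chiral pool), and only one ortho carbon is free, so the bond forms at C8a.
5. The ether comes from Mitsunobu coupling of a phenol‑aldehyde with an allylic alcohol made by cross‑metathesis.

## Route

**Step 1**
Reactants: 1 (S)‑but‑3‑ene‑1,2‑diol
Product: 2 (S)‑1‑(TBSO)but‑3‑en‑2‑ol
Conditions: TBSCl, imidazole, CH2Cl2, 0 °C
Reagents that add atoms: TBSCl, CC(C)(C)[Si](C)(C)Cl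
Why: The primary OH is silylated selectively (silyl protection). The stereocentre is untouched.

**Step 2**
Reactants: 3 2‑methoxy‑4‑vinylphenol (4‑vinylguaiacol)
Product: 4 1‑(benzyloxy)‑2‑methoxy‑4‑vinylbenzene
Conditions: BnBr, K2CO3, DMF, rt
Reagents that add atoms: BnBr, BrCc1ccccc1
Why: Williamson O‑benzylation of the phenol gives the cross‑metathesis partner.

**Step 3**
Reactants: 2 (2 equiv) and 4
Product: 5 (S,E)‑4‑[4‑(benzyloxy)‑3‑methoxyphenyl]‑1‑(TBSO)but‑3‑en‑2‑ol
Conditions: Hoveyda–Grubbs II (5 mol %), CH2Cl2, 40 °C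
Reagents that add atoms: none
Why: Cross‑metathesis of the terminal alkene with a styrene gives the E‑styryl carbinol. The allylic stereocentre is retained.

**Step 4**
Reactants: 5 and 6 (4‑(benzyloxy)‑3‑hydroxybenzaldehyde)
Product: 7 4‑(benzyloxy)‑3‑{[(R,E)‑4‑(4‑benzyloxy‑3‑methoxyphenyl)‑1‑(TBSO)but‑3‑en‑2‑yl]oxy}benzaldehyde
Conditions: PPh3, DIAD, toluene, 0 °C → rt
Reagents that add atoms: none
Why: Mitsunobu etherification of the acidic phenol inverts the carbinol, so (S)‑alcohol gives (R)‑aryl allyl ether. Non‑polar solvent and low temperature disfavour ionisation.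

**Step 5**
Reactants: 7
Product: 8 4‑(benzyloxy)‑2‑[(1S,2E)‑1‑(4‑benzyloxy‑3‑methoxyphenyl)‑4‑(TBSO)but‑2‑en‑1‑yl]‑3‑hydroxybenzaldehyde
Conditions: PhNEt2, BHT, 200 °C, microwave, sealed tube
Reagents that add atoms: none
Why: Aromatic Claisen rearrangement goes through a chair transition state with the CH2OTBS group equatorial. The bond forms suprafacially at the only free ortho carbon (C2 of the benzaldehyde; the meta‑CHO also favours this site). This gives the E‑alkene and sets the diaryl‑methine C1 as (S) by chirality transfer.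

**Step 6**
Reactants: 8
Product: 9 the 3‑methyl ether of 8
Conditions: MeI, K2CO3, acetone, 40 °C
Reagents that add atoms: MeI, CI
Why: Phenol O‑methylation installs the C8 OMe. It is the only free phenol, and mild conditions avoid deprotonating C1–H.

**Step 7**
Reactants: 9
Product: 10 (E)‑allylic alcohol, 4‑(benzyloxy)‑2‑[(1S,2E)‑1‑(4‑benzyloxy‑3‑methoxyphenyl)‑4‑hydroxybut‑2‑en‑1‑yl]‑3‑methoxybenzaldehyde
Conditions: TBAF, AcOH, THF, 0 °C
Reagents that add atoms: none
Why: AcOH‑buffered fluoride removes the primary TBS group. The benzyl ethers, aldehyde and C1–H survive.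

**Step 8**
Reactants: 10
Product: 11 4‑(benzyloxy)‑2‑[(1S)‑1‑(4‑benzyloxy‑3‑methoxyphenyl)‑4‑oxo‑2‑vinylbutyl]‑3‑methoxybenzaldehyde (C2 as an epimeric mixture)
Conditions: CH2=CHOEt (excess), Pd(OAc)2/1,10‑phenanthroline (5 mol %), CH2Cl2, rt; then PhMe, 150 °C, sealed tube
Reagents that add atoms: ethyl vinyl ether, C=COCC (contributes the CH2CHO unit)
Why: Transvinylation gives the allyl vinyl ether, which undergoes Claisen rearrangement (chair transition state) to form the C2–C3 bond. The vinyl group carries the future C9. C2 is set only with modest bias from C1 and is corrected in step 11.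

**Step 9**
Reactants: 11
Product: 12 (1S)‑7‑(benzyloxy)‑1‑[4‑(benzyloxy)‑3‑methoxyphenyl]‑8‑methoxy‑2‑vinyl‑1,2‑dihydronaphthalene‑3‑carbaldehyde
Conditions: pyrrolidine (20 mol %), AcOH (20 mol %), PhMe, 50 °C
Reagents that add atoms: none
Why: Enamine‑catalysed intramolecular aldol condensation closes the six‑membered ring (C3–C4) and dehydrates to the conjugated enal. C1 and C2 are untouched, and C2–H is not activated.

**Step 10**
Reactants: 12
Product: 13 (1S)‑1,2‑dihydronaphthalene‑2,3‑dicarbaldehyde (7‑OBn, 1‑aryl with 4‑OBn‑3‑OMe, 8‑OMe; C2 epimeric)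
Conditions: OsO4 (5 mol %), NaIO4 (4 equiv), 2,6‑lutidine, dioxane/H2O 3:1, rt
Reagents that add atoms: NaIO4, [Na+].[O-]I(=O)(=O)=O (oxygen of the new CHO)
Why: Lemieux–Johnson cleavage (dihydroxylation then periodate cleavage) attacks the unhindered monosubstituted vinyl group in preference to the electron‑poor trisubstituted enal alkene.

**Step 11**
Reactants: 13
Product: 14 (1S,2R)‑2,3‑dicarbaldehyde, COc1cc([C@H]2c3c(ccc(OCc4ccccc4)c3OC)C=C(C=O)[C@@H]2C=O)ccc1OCc1ccccc1
Conditions: DBU (10 mol %), CH2Cl2, 0 °C → rt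
Reagents that add atoms: none
Why: Base‑catalysed enolisation at C2 (α to the aliphatic aldehyde) equilibrates to the trans isomer. This isomer is expected to be favoured because C1‑aryl is pseudo‑axial (peri OMe strain) and the C2 substituent is pseudo‑axial (A(1,2) strain with the C3 CHO). The result is (1S,2R), with C1 fixed.

**Step 12**
Reactants: 14
Product: 15 (1S,2R)‑7‑(benzyloxy)‑1‑[4‑(benzyloxy)‑3‑methoxyphenyl]‑2‑(hydroxymethyl)‑8‑methoxy‑1,2‑dihydronaphthalene‑3‑carbaldehyde
Conditions: NaBH(OAc)3 (1.1 equiv), MeCN, 0 °C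
Reagents that add atoms: none (hydride only)
Why: This mild borohydride reduces the aliphatic aldehyde in preference to the conjugated aryl enal, and the mildly acidic conditions do not epimerise C2.

**Step 13**
Reactants: 15
Product: 16 Vitedoin A, (1S,2R)‑7‑hydroxy‑1‑(4‑hydroxy‑3‑methoxyphenyl)‑2‑(hydroxymethyl)‑8‑methoxy‑1,2‑dihydronaphthalene‑3‑carbaldehyde
Conditions: BCl3, pentamethylbenzene, CH2Cl2, −78 °C
Reagents that add atoms: none
Why: Low‑temperature BCl3 debenzylation with a cation scavenger cleaves both aryl benzyl ethers and leaves the aryl methyl ethers and the enal intact. Hydrogenolysis is avoided because it would reduce the C3=C4 double bond.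

## Compound list
1 | (S)‑but‑3‑ene‑1,2‑diol | O[C@H](CO)C=C | starting material
2 | (S)‑1‑(TBSO)but‑3‑en‑2‑ol | O[C@H](CO[Si](C)(C)C(C)(C)C)C=C | intermediate
3 | 2‑methoxy‑4‑vinylphenol | C=Cc1ccc(O)c(OC)c1 | starting material
4 | 4‑benzyloxy‑3‑methoxystyrene | C=Cc1ccc(OCc2ccccc2)c(OC)c1 | intermediate
5 | (S,E)‑allylic alcohol | O[C@H](CO[Si](C)(C)C(C)(C)C)/C=C/c1ccc(OCc2ccccc2)c(OC)c1 | intermediate
6 | 4‑(benzyloxy)‑3‑hydroxybenzaldehyde | O=Cc1ccc(OCc2ccccc2)c(O)c1 | starting material
7 | (R,E)‑aryl allyl ether | O=Cc1ccc(OCc2ccccc2)c(O[C@@H](CO[Si](C)(C)C(C)(C)C)/C=C/c2ccc(OCc3ccccc3)c(OC)c2)c1 | intermediate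
8 | Claisen product (phenol) | O=Cc1ccc(OCc2ccccc2)c(O)c1[C@H](c1ccc(OCc2ccccc2)c(OC)c1)/C=C/CO[Si](C)(C)C(C)(C)C | intermediate
9 | O‑methyl ether | O=Cc1ccc(OCc2ccccc2)c(OC)c1[C@H](c1ccc(OCc2ccccc2)c(OC)c1)/C=C/CO[Si](C)(C)C(C)(C)C | intermediate
10 | allylic alcohol | O=Cc1ccc(OCc2ccccc2)c(OC)c1[C@H](c1ccc(OCc2ccccc2)c(OC)c1)/C=C/CO | intermediate
11 | vinyl/CH2CHO aldehyde (C2 epimers) | O=Cc1ccc(OCc2ccccc2)c(OC)c1[C@H](c1ccc(OCc2ccccc2)c(OC)c1)C(C=C)CC=O | intermediate
12 | 2‑vinyl dihydronaphthalene enal (C2 epimers) | COc1cc([C@H]2c3c(ccc(OCc4ccccc4)c3OC)C=C(C=O)C2C=C)ccc1OCc1ccccc1 | intermediate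
13 | dialdehyde (C2 epimers) | COc1cc([C@H]2c3c(ccc(OCc4ccccc4)c3OC)C=C(C=O)C2C=O)ccc1OCc1ccccc1 | intermediate
14 | trans dialdehyde | COc1cc([C@H]2c3c(ccc(OCc4ccccc4)c3OC)C=C(C=O)[C@@H]2C=O)ccc1OCc1ccccc1 | intermediate
15 | dibenzyl hydroxy‑enal | COc1cc([C@H]2c3c(ccc(OCc4ccccc4)c3OC)C=C(C=O)[C@@H]2CO)ccc1OCc1ccccc1 | intermediate
16 | Vitedoin A | COc1cc([C@H]2c3c(ccc(O)c3OC)C=C(C=O)[C@@H]2CO)ccc1O | target

**Total steps:** 13. **Longest linear sequence:** 12 (1 → 2 → 5 → 7 → 8 → 9 → 10 → 11 → 12 → 13 → 14 → 15 → 16).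

## Three steps most likely to fail
1. **Step 5 (aromatic Claisen).** The ortho carbon is hindered (between OR and CHO), 200 °C is needed, and some loss of ee is possible.
   Fallback: change the strategy to an intramolecular dehydro‑Diels–Alder of a 3‑arylpropargyl cinnamate. Use a glyceraldehyde‑derived propargylic carbinol tether that is later cleaved by reduction then NaIO4, and block the competing ortho position with a removable halogen.
2. **Step 4 (Mitsunobu).** The electron‑rich styryl carbinol can ionise, or react by SN2′, and erode the stereochemistry.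
   Fallback: form the ether by Cu‑catalysed Ullmann C–O coupling of the alcohol with 3‑iodo‑4‑benzyloxybenzaldehyde. This proceeds with retention, so start from (R)‑3‑butene‑1,2‑diol.
3. **Step 8 (vinyl ether Claisen with the free aryl aldehyde).** Yield and C2 selectivity are uncertain, and the equilibration in step 11 must favour trans.
   Fallback: oxidise allylic alcohol 10 to the enal after masking ArCHO as its dimethyl acetal. Then add a vinylcuprate in conjugate fashion, unmask, and close the ring by aldol condensation, with C2 again set by equilibration.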